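**Plan**
Retrosynthetic cuts: the thirteen benzyl ethers; then, in one operation, the interflavan C4–C8 bond and the C4–C4a bond of the upper pyran ring, which leaves an acyclic α-acyloxy aldehyde and the protected lower unit; then the upper 3-O-galloyl ester, the O1–C8a aryl ether bond and the C2–C3 bond.
Forward order: the lower unit is taken ring-complete from (−)-epicatechin; the upper chain O1–C2–C3–C4 is built open (C2–C3 by alkoxyallylboration, O1–C8a by copper-catalysed O-arylation, then ester and alkene cleavage); the upper pyran ring (O1, C2, C3, C4, C4a, C8a) closes last, in the flask in which C4 is joined to C8.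
Enabling feature: C4 of the upper unit is a methine between two phloroglucinol-type rings (upper ring A through C4a, lower ring A through C8), so it can enter as an aldehyde carbon that is arylated twice; upper ring A is a symmetric 3,5-dioxygenated phenyl ether on O1 whose two ortho carbons are equivalent.
Stereochemistry: upper C2 and C3 come from a reagent-controlled syn alkoxyallylboration (the O-arylation makes its bond at the aryl carbon and leaves C2 untouched); C4 is set stereoconvergently from a planar benzylic cation attacked anti to the α-oriented 2-aryl and 3-acyloxy groups; the lower unit comes from the chiral pool.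

Key step: step 8

Remark: 3-(methoxymethoxy)prop-1-ene and 1-bromo-3,5-bis(benzyloxy)benzene are taken as catalogue compounds; each is otherwise one etherification from allyl alcohol or 5-bromoresorcinol.

**Step 1**
Reactants: 1 (−)-epicatechin
Product: 2 5,7,3′,4′-tetra-O-benzyl-(−)-epicatechin
Conditions: BnBr (4.4 equiv), K2CO3 (5 equiv), DMF, 0 °C to rt, argon
Reagents that add atoms: benzyl bromide, BrCc1ccccc1
Why: Williamson O-benzylation in which K2CO3 deprotonates the four phenols but not the aliphatic 3-OH, so 2 should form with the 3-OH free and both stereocentres untouched (low temperature and exclusion of air limit base-induced C2 epimerisation and C-benzylation).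

**Step 2**
Reactants: 2 5,7,3′,4′-tetra-O-benzyl-(−)-epicatechin; 3 3,4,5-tris(benzyloxy)benzoic acid
Product: 4 5,7,3′,4′-tetra-O-benzyl-(−)-epicatechin 3-O-[3,4,5-tris(benzyloxy)benzoate]
Conditions: 3 (1.5 equiv), DCC (1.6 equiv), DMAP (0.3 equiv), CH2Cl2, rt
Reagents that add atoms: none
Why: Steglich esterification of the secondary 3-OH, which involves no stereocentre and gives the nucleophile for step 8 with C8 and C6 free.

**Step 3**
Reactants: 5 4-(benzyloxy)benzaldehyde; 6 3-(methoxymethoxy)prop-1-ene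
Product: 9 (1R,2R)-1-[4-(benzyloxy)phenyl]-2-(methoxymethoxy)but-3-en-1-ol, via (Z)-alkoxyallylborane 7 (not isolated), via O-borinate 8 (not isolated)
Conditions: 6 (1.3 equiv), s-BuLi (1.2 equiv), THF, −78 °C; (−)-Ipc2BOMe [(−)-B-methoxydiisopinocampheylborane, from (+)-α-pinene] (1.2 equiv); BF3·OEt2 (1.5 equiv); then 5, −78 °C to rt; NaOH, H2O2, rt
Reagents that add atoms: none
Why: Brown asymmetric alkoxyallylboration, in which deprotonation of 6 and transfer to boron give 7 with (Z) geometry, a closed chair transition state turns that geometry into the syn (threo) relation of C1–OH and C2–OMOM, and the isopinocampheyl groups direct attack to the Si face of 5, which should set both centres as (1R,2R).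

**Step 4**
Reactants: 9 (1R,2R)-1-[4-(benzyloxy)phenyl]-2-(methoxymethoxy)but-3-en-1-ol; 10 1-bromo-3,5-bis(benzyloxy)benzene
Product: 11 (1R,2R)-1-[3,5-bis(benzyloxy)phenoxy]-1-[4-(benzyloxy)phenyl]-2-(methoxymethoxy)but-3-ene
Conditions: 10 (1.5 equiv), CuI (10 mol%), 3,4,7,8-tetramethyl-1,10-phenanthroline (20 mol%), Cs2CO3 (2 equiv), 4 Å MS, toluene, 110 °C
Reagents that add atoms: none
Why: Ullmann-type copper-catalysed C–O cross-coupling of a secondary benzylic alcohol with an aryl bromide, in which the new bond is made at the aryl carbon so that the carbinol centre is carried over with retention, and the copper catalyst should leave the terminal alkene alone.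

**Step 5**
Reactants: 11 (1R,2R)-1-[3,5-bis(benzyloxy)phenoxy]-1-[4-(benzyloxy)phenyl]-2-(methoxymethoxy)but-3-ene
Product: 13 (1R,2R)-1-[3,5-bis(benzyloxy)phenoxy]-1-[4-(benzyloxy)phenyl]but-3-en-2-ol, via bromomethyl ether 12 (not isolated)
Conditions: Me2BBr (2.5 equiv), CH2Cl2, −78 °C; then THF/saturated aqueous NaHCO3, 0 °C
Reagents that add atoms: none
Why: Lewis-acid cleavage of a methoxymethyl ether by a bromodialkylborane, in which boron binds the unhindered and most basic acetal oxygen and bromide gives 12 that is hydrolysed on work-up, while at −78 °C the weakly basic aryl ether oxygens (benzyl ethers and the benzylic C1–OAr bond) should not be activated; no stereocentre is touched.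

**Step 6**
Reactants: 13 (1R,2R)-1-[3,5-bis(benzyloxy)phenoxy]-1-[4-(benzyloxy)phenyl]but-3-en-2-ol; 3 3,4,5-tris(benzyloxy)benzoic acid
Product: 14 (1R,2R)-1-[3,5-bis(benzyloxy)phenoxy]-1-[4-(benzyloxy)phenyl]but-3-en-2-yl 3,4,5-tris(benzyloxy)benzoate
Conditions: 3 (1.5 equiv), DCC (1.6 equiv), DMAP (0.5 equiv), CH2Cl2, 0 °C to rt
Reagents that add atoms: none
Why: Steglich esterification of the hindered secondary alcohol without change at either stereocentre; the ester is introduced only now because it would migrate or be cleaved under the basic conditions of step 4, and it later acts as the participating group at C3.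

**Step 7**
Reactants: 14 (1R,2R)-1-[3,5-bis(benzyloxy)phenoxy]-1-[4-(benzyloxy)phenyl]but-3-en-2-yl 3,4,5-tris(benzyloxy)benzoate
Product: 16 (2S,3R)-3-[3,5-bis(benzyloxy)phenoxy]-3-[4-(benzyloxy)phenyl]-1-oxopropan-2-yl 3,4,5-tris(benzyloxy)benzoate, via vicinal diol 15 (not isolated)
Conditions: OsO4 (2 mol%), NaIO4 (3 equiv), 2,6-lutidine (2 equiv), dioxane/H2O 3:1, 0 °C to rt; crude 16 dried by azeotrope with toluene and used at once
Reagents that add atoms: osmium tetroxide, O=[Os](=O)(=O)=O; sodium periodate, [Na+].[O-]I(=O)(=O)=O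
Why: Lemieux–Johnson oxidation, in which catalytic dihydroxylation of the only alkene and periodate cleavage of 15 as it forms expose C4 at the aldehyde oxidation level without touching the electron-rich arenes, while the buffered medium and immediate use of crude 16 guard the α-stereocentre and the β-aryloxy group.

**Step 8**
Reactants: 16 (2S,3R)-3-[3,5-bis(benzyloxy)phenoxy]-3-[4-(benzyloxy)phenyl]-1-oxopropan-2-yl 3,4,5-tris(benzyloxy)benzoate; 4 5,7,3′,4′-tetra-O-benzyl-(−)-epicatechin 3-O-[3,4,5-tris(benzyloxy)benzoate]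
Product: 19 tridecabenzyl ether of the target (4β→8 dimer; upper unit 2R,3R,4R; lower unit 2R,3R), via flavan-4-ol 17 (not isolated), via C4 benzylic cation 18 (not isolated)
Conditions: 4 (3 equiv), Sc(OTf)3 (15 mol%), 4 Å MS, CH2Cl2 (0.02 M in 16), −40 to 0 °C; excess 4 recovered by chromatography
Reagents that add atoms: none
Why: Proposed new method: Sc(OTf)3 activates the α-acyloxy aldehyde of 16 and the tethered 3,5-bis(benzyloxy)phenoxy ring attacks through either of its two equivalent ortho carbons (6-exo-trig Friedel–Crafts hydroxyalkylation), which closes the pyran ring by the C4–C4a bond and gives 17 as a mixture of C4 epimers. The same acid ionises both epimers of 17 to the planar cation 18, stabilised by the new 5,7-dioxygenated ring A and bridged on its α face by the carbonyl oxygen of the 3-O-galloyl group, and C8 of 4 then forms the C4–C8 bond, so the mixture converges on one product. The closest known reaction types are the Lewis-acid-catalysed twofold arylation of aldehydes by electron-rich arenes (Baeyer-type triarylmethane synthesis and its ring-forming variants that give 9-arylxanthenes) and the Lewis-acid-promoted C4 arylation of 4-oxygenated flavan-3-ol derivatives by flavan nucleophiles; joining the two on an acyclic β-aryloxy aldehyde is the untested part. C4 is the only new stereocentre and is set in the capture of 18: the arene enters on the β face, anti to the 2-aryl and 3-acyloxy groups that both lie on the α face, which should give the 3,4-trans (4β, 4R) configuration. The step needs ring closure to be faster than attack of 4 on the aldehyde (secured by the three-atom tether, the high nucleophilicity of the phloroglucinol-type ring and dilution; if 4 adds first, the carbinol so formed ionises and the tethered ring closes anti to the bridging ester to the same product), C8 rather than C6 attack in 4 (the usual preference of 5,7-di-O-benzylflavans) and capture by 4 rather than by a second molecule of 17 (three equivalents of 4).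

**Step 9**
Reactants: 19 tridecabenzyl ether of the target
Product: 20 (−)-epiafzelechin 3-O-gallate-(4β→8)-(−)-epicatechin 3-O-gallate (upper unit 2R,3R,4R; lower unit 2R,3R)
Conditions: H2 (1 atm), Pd(OH)2/C (20 wt% Pd), THF/MeOH/H2O 20:1:1, rt; filtration, Sephadex LH-20
Reagents that add atoms: none
Why: Heterogeneous hydrogenolysis of all thirteen O-benzyl groups under neutral conditions, under which the aryl esters, the flavan C2–O1 bonds and the C4–C8 bond should not be cleaved, so all five stereocentres are retained.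

**Compound list**
1 | (−)-epicatechin, (2R,3R) | O[C@@H]1Cc2c(O)cc(O)cc2O[C@@H]1c1ccc(O)c(O)c1 | starting material
2 | 5,7,3′,4′-tetra-O-benzyl-(−)-epicatechin | O[C@@H]1Cc2c(OCc3ccccc3)cc(OCc3ccccc3)cc2O[C@@H]1c1ccc(OCc3ccccc3)c(OCc3ccccc3)c1 | intermediate
3 | 3,4,5-tris(benzyloxy)benzoic acid | OC(=O)c1cc(OCc2ccccc2)c(OCc2ccccc2)c(OCc2ccccc2)c1 | starting material
4 | 5,7,3′,4′-tetra-O-benzyl-(−)-epicatechin 3-O-[3,4,5-tris(benzyloxy)benzoate] | O=C(O[C@@H]1Cc2c(OCc3ccccc3)cc(OCc3ccccc3)cc2O[C@@H]1c1ccc(OCc3ccccc3)c(OCc3ccccc3)c1)c1cc(OCc3ccccc3)c(OCc3ccccc3)c(OCc3ccccc3)c1 | intermediate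
5 | 4-(benzyloxy)benzaldehyde | O=Cc1ccc(OCc2ccccc2)cc1 | starting material
6 | 3-(methoxymethoxy)prop-1-ene | C=CCOCOC | starting material
7 | (Z)-[3-(methoxymethoxy)prop-2-en-1-yl]diisopinocampheylborane (isopinocampheyl groups from (+)-α-pinene) | COCO/C=C\CB([C@@H]1C[C@@H]2C[C@H]([C@H]1C)C2(C)C)[C@@H]1C[C@@H]2C[C@H]([C@H]1C)C2(C)C | intermediate
8 | diisopinocampheylborinic ester of 9 (O-borinate) | COCO[C@@H]([C@H](OB([C@@H]1C[C@@H]2C[C@H]([C@H]1C)C2(C)C)[C@@H]1C[C@@H]2C[C@H]([C@H]1C)C2(C)C)c1ccc(OCc2ccccc2)cc1)C=C | intermediate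
9 | (1R,2R)-1-[4-(benzyloxy)phenyl]-2-(methoxymethoxy)but-3-en-1-ol | COCO[C@@H]([C@H](O)c1ccc(OCc2ccccc2)cc1)C=C | intermediate
10 | 1-bromo-3,5-bis(benzyloxy)benzene | Brc1cc(OCc2ccccc2)cc(OCc2ccccc2)c1 | starting material
11 | (1R,2R)-1-[3,5-bis(benzyloxy)phenoxy]-1-[4-(benzyloxy)phenyl]-2-(methoxymethoxy)but-3-ene | COCO[C@@H]([C@H](Oc1cc(OCc2ccccc2)cc(OCc2ccccc2)c1)c1ccc(OCc2ccccc2)cc1)C=C | intermediate
12 | (1R,2R)-1-[3,5-bis(benzyloxy)phenoxy]-1-[4-(benzyloxy)phenyl]-2-(bromomethoxy)but-3-ene | BrCO[C@@H]([C@H](Oc1cc(OCc2ccccc2)cc(OCc2ccccc2)c1)c1ccc(OCc2ccccc2)cc1)C=C | intermediate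
13 | (1R,2R)-1-[3,5-bis(benzyloxy)phenoxy]-1-[4-(benzyloxy)phenyl]but-3-en-2-ol | O[C@@H]([C@H](Oc1cc(OCc2ccccc2)cc(OCc2ccccc2)c1)c1ccc(OCc2ccccc2)cc1)C=C | intermediate
14 | (1R,2R)-1-[3,5-bis(benzyloxy)phenoxy]-1-[4-(benzyloxy)phenyl]but-3-en-2-yl 3,4,5-tris(benzyloxy)benzoate | O=C(O[C@@H]([C@H](Oc1cc(OCc2ccccc2)cc(OCc2ccccc2)c1)c1ccc(OCc2ccccc2)cc1)C=C)c1cc(OCc2ccccc2)c(OCc2ccccc2)c(OCc2ccccc2)c1 | intermediate
15 | (1R,2R)-1-[3,5-bis(benzyloxy)phenoxy]-1-[4-(benzyloxy)phenyl]-3,4-dihydroxybutan-2-yl 3,4,5-tris(benzyloxy)benzoate (both epimers at C3) | O=C(O[C@@H]([C@H](Oc1cc(OCc2ccccc2)cc(OCc2ccccc2)c1)c1ccc(OCc2ccccc2)cc1)C(O)CO)c1cc(OCc2ccccc2)c(OCc2ccccc2)c(OCc2ccccc2)c1 | intermediate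
16 | (2S,3R)-3-[3,5-bis(benzyloxy)phenoxy]-3-[4-(benzyloxy)phenyl]-1-oxopropan-2-yl 3,4,5-tris(benzyloxy)benzoate | O=C(O[C@@H]([C@H](Oc1cc(OCc2ccccc2)cc(OCc2ccccc2)c1)c1ccc(OCc2ccccc2)cc1)C=O)c1cc(OCc2ccccc2)c(OCc2ccccc2)c(OCc2ccccc2)c1 | intermediate
17 | 5,7,4′-tri-O-benzyl-4-hydroxy-(−)-epiafzelechin 3-O-[3,4,5-tris(benzyloxy)benzoate] (2R,3R; both epimers at C4) | O=C(O[C@@H]1C(O)c2c(OCc3ccccc3)cc(OCc3ccccc3)cc2O[C@@H]1c1ccc(OCc3ccccc3)cc1)c1cc(OCc3ccccc3)c(OCc3ccccc3)c(OCc3ccccc3)c1 | intermediate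
18 | C4 benzylic cation derived from 17 (2R,3R; written as its triflate ion pair) | O=C(O[C@@H]1[CH+]c2c(OCc3ccccc3)cc(OCc3ccccc3)cc2O[C@@H]1c1ccc(OCc3ccccc3)cc1)c1cc(OCc3ccccc3)c(OCc3ccccc3)c(OCc3ccccc3)c1.[O-]S(=O)(=O)C(F)(F)F | intermediate
19 | [5,7,4′-tri-O-benzyl-(−)-epiafzelechin 3-O-(3,4,5-tri-O-benzylgallate)]-(4β→8)-[5,7,3′,4′-tetra-O-benzyl-(−)-epicatechin 3-O-(3,4,5-tri-O-benzylgallate)]; upper unit 2R,3R,4R, lower unit 2R,3R | O=C(O[C@@H]1[C@@H](c2c(OCc4ccccc4)cc(OCc4ccccc4)c3c2O[C@H](c2ccc(OCc4ccccc4)c(OCc4ccccc4)c2)[C@H](OC(=O)c2cc(OCc4ccccc4)c(OCc4ccccc4)c(OCc4ccccc4)c2)C3)c2c(OCc4ccccc4)cc(OCc4ccccc4)cc2O[C@@H]1c1ccc(OCc4ccccc4)cc1)c1cc(OCc4ccccc4)c(OCc4ccccc4)c(OCc4ccccc4)c1 | intermediate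
20 | (−)-epiafzelechin 3-O-gallate-(4β→8)-(−)-epicatechin 3-O-gallate; upper unit 2R,3R,4R, lower unit 2R,3R | O=C(O[C@@H]1[C@@H](c2c(O)cc(O)c3c2O[C@H](c2ccc(O)c(O)c2)[C@H](OC(=O)c2cc(O)c(O)c(O)c2)C3)c2c(O)cc(O)cc2O[C@@H]1c1ccc(O)cc1)c1cc(O)c(O)c(O)c1 | target

**Step count and risks**
Total step count: 9. Longest linear sequence: 7 steps (steps 3 to 9, from 5 and 6); the lower unit joins after 2 steps.

Step 8 (key step, proposed new method). The cascade may fail through attack of 4 on the aldehyde before ring closure and onward double arylation, through self-condensation of the cyclised electrophile, through β-elimination of the aryloxy group from 16 under the acid, or through C6 attack in 4. The fallback uses only established flavan chemistry and takes the upper pyran ring from a natural flavan instead of closing it. It sets out from nucleophile 4 and acid 3 and returns at 19. Commercial (−)-epiafzelechin F1 is perbenzylated (BnBr, K2CO3, DMF) to 5,7,4′-tri-O-benzyl-(−)-epiafzelechin F2. Oxidation of F2 at C4 with DDQ in the presence of 2-ethoxyethanol (CH2Cl2, rt) should give 4β-(2-ethoxyethoxy)-5,7,4′-tri-O-benzyl-(−)-epiafzelechin F3. Esterification with 3 (DCC, DMAP, CH2Cl2) gives the 3-O-[3,4,5-tris(benzyloxy)benzoate] of F3 F4. Condensation of F4 with 4 (3 equiv) under TMSOTf catalysis (CH2Cl2, −78 °C) should then deliver 19 with the same 4β selectivity.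

Step 4. Coupling of the hindered secondary alkoxide may be slow, so that oxidation of the alcohol to the aryl ketone, reduction of the aryl bromide or thermal decay of 9 take over. The fallback forms the C–O bond at carbon with inversion instead of at the aryl carbon with retention; it sets out from 9 and returns at 11. Oxidation of 9 with Dess–Martin periodinane (NaHCO3, CH2Cl2, 0 °C) gives (2R)-1-[4-(benzyloxy)phenyl]-2-(methoxymethoxy)but-3-en-1-one F5. Chelation-controlled reduction with Zn(BH4)2 (Et2O, −30 °C) should give the anti alcohol (1S,2R)-1-[4-(benzyloxy)phenyl]-2-(methoxymethoxy)but-3-en-1-ol F6. Mitsunobu etherification of F6 with 3,5-bis(benzyloxy)phenol (PPh3, DIAD, toluene, 0 °C) inverts C1 and gives 11. The weak points of this fallback are enolisation of F5 and partial ionisation at the electron-rich benzylic carbon during the Mitsunobu step.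

Step 7. The α-acyloxy aldehyde may lose 3,5-bis(benzyloxy)phenol by β-elimination, epimerise at the α-carbon, or the ester may migrate within the transient diol before cleavage. The fallback avoids the free α-acyloxy aldehyde by carrying C4 as a dimethyl acetal; it sets out from 13 and returns at 19. Lemieux–Johnson cleavage of 13 (OsO4, NaIO4, 2,6-lutidine, dioxane/H2O) gives (2S,3R)-3-[3,5-bis(benzyloxy)phenoxy]-3-[4-(benzyloxy)phenyl]-2-hydroxypropanal F7, which is taken crude into HC(OMe)3, MeOH and PPTS to give (1R,2S)-1-[3,5-bis(benzyloxy)phenoxy]-1-[4-(benzyloxy)phenyl]-3,3-dimethoxypropan-2-ol F8. Esterification with 3 (DCC, DMAP) gives (1R,2S)-1-[3,5-bis(benzyloxy)phenoxy]-1-[4-(benzyloxy)phenyl]-3,3-dimethoxypropan-2-yl 3,4,5-tris(benzyloxy)benzoate F9, a storable compound. Treatment of F9 and 4 (3 equiv) with TMSOTf (10 mol%, CH2Cl2, −78 to −40 °C) should pass through the acetal-derived oxocarbenium ion, ring closure and C4 arylation to 19.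

**Further compounds**
F1 | step 8 | (−)-epiafzelechin, (2R,3R) | O[C@@H]1Cc2c(O)cc(O)cc2O[C@@H]1c1ccc(O)cc1
F2 | step 8 | 5,7,4′-tri-O-benzyl-(−)-epiafzelechin | O[C@@H]1Cc2c(OCc3ccccc3)cc(OCc3ccccc3)cc2O[C@@H]1c1ccc(OCc3ccccc3)cc1
F3 | step 8 | 4β-(2-ethoxyethoxy)-5,7,4′-tri-O-benzyl-(−)-epiafzelechin | O[C@@H]1[C@@H](OCCOCC)c2c(OCc3ccccc3)cc(OCc3ccccc3)cc2O[C@@H]1c1ccc(OCc3ccccc3)cc1
F4 | step 8 | 4β-(2-ethoxyethoxy)-5,7,4′-tri-O-benzyl-(−)-epiafzelechin 3-O-[3,4,5-tris(benzyloxy)benzoate] | O=C(O[C@@H]1[C@@H](OCCOCC)c2c(OCc3ccccc3)cc(OCc3ccccc3)cc2O[C@@H]1c1ccc(OCc3ccccc3)cc1)c1cc(OCc3ccccc3)c(OCc3ccccc3)c(OCc3ccccc3)c1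
F5 | step 4 | (2R)-1-[4-(benzyloxy)phenyl]-2-(methoxymethoxy)but-3-en-1-one | COCO[C@@H](C(=O)c1ccc(OCc2ccccc2)cc1)C=C
F6 | step 4 | (1S,2R)-1-[4-(benzyloxy)phenyl]-2-(methoxymethoxy)but-3-en-1-ol | COCO[C@@H]([C@@H](O)c1ccc(OCc2ccccc2)cc1)C=C
F7 | step 7 | (2S,3R)-3-[3,5-bis(benzyloxy)phenoxy]-3-[4-(benzyloxy)phenyl]-2-hydroxypropanal | O[C@@H]([C@H](Oc1cc(OCc2ccccc2)cc(OCc2ccccc2)c1)c1ccc(OCc2ccccc2)cc1)C=O
F8 | step 7 | (1R,2S)-1-[3,5-bis(benzyloxy)phenoxy]-1-[4-(benzyloxy)phenyl]-3,3-dimethoxypropan-2-ol | O[C@@H]([C@H](Oc1cc(OCc2ccccc2)cc(OCc2ccccc2)c1)c1ccc(OCc2ccccc2)cc1)C(OC)OC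
F9 | step 7 | (1R,2S)-1-[3,5-bis(benzyloxy)phenoxy]-1-[4-(benzyloxy)phenyl]-3,3-dimethoxypropan-2-yl 3,4,5-tris(benzyloxy)benzoate | O=C(O[C@@H]([C@H](Oc1cc(OCc2ccccc2)cc(OCc2ccccc2)c1)c1ccc(OCc2ccccc2)cc1)C(OC)OC)c1cc(OCc2ccccc2)c(OCc2ccccc2)c(OCc2ccccc2)c1
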